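**Strategy**

The plan rests on the bond between C3 of the chroman (pyran ring C) and C1' of the tetramethoxyphenyl ring B. C3 and C4 are raised one oxidation level, to the C3=C4 alkene of a 2H-chromene conjugated with ring A. A rhodium/chiral-diene-catalysed asymmetric hydroarylation then delivers the 2,3,4,5-tetramethoxyphenyl group of a boronic acid to C3 and hydrogen to C4 in one operation: ring A directs rhodium to benzylic C4, so the aryl group lands on C3, and the ligand sets the only stereocentre (3S). The precursors are flat, achiral 7-benzyloxy-8-methoxy-2H-chromene and (2,3,4,5-tetramethoxyphenyl)boronic acid; hydrogenolysis of the benzyl ether completes the route.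

Key step: step 5

Remark: the sense of induction of the diene ligand is a prediction; the antipode meant is the one that delivers the aryl group to the Re face of C3 of chromene 4 (C2 > C4 > H), which gives 3S, and catalyst-bound organometallic species are described in the Why lines and not numbered.

**Route**

Step 1
Reactants: 1 2-methoxybenzene-1,3-diol (2-methoxyresorcinol)
Product: 2 3-(benzyloxy)-2-methoxyphenol
Conditions: BnBr (1.0 equiv), K2CO3 (1.1 equiv), acetone, reflux
Reagents that add atoms: benzyl bromide, BrCc1ccccc1
Why: Williamson etherification of a symmetric diol with one equivalent of halide should give the mono-ether as the main product of a statistical alkylation, the dibenzyl ether and unreacted 1 being separable by polarity and acidity and 1 being recycled.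

Step 2
Reactants: 2 3-(benzyloxy)-2-methoxyphenol
Product: 3 1-(benzyloxy)-2-methoxy-3-(prop-2-yn-1-yloxy)benzene
Conditions: propargyl bromide (1.3 equiv), K2CO3, DMF, rt
Reagents that add atoms: propargyl bromide, C#CCBr
Why: Williamson etherification (SN2) of the remaining phenol under mild carbonate conditions that leave the benzyl ether and the terminal alkyne untouched.

Step 3
Reactants: 3 1-(benzyloxy)-2-methoxy-3-(prop-2-yn-1-yloxy)benzene
Product: 4 7-(benzyloxy)-8-methoxy-2H-chromene
Conditions: Ph3PAuNTf2 (2 mol %), CH2Cl2, rt
Reagents that add atoms: none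
Why: Gold(I)-catalysed intramolecular alkyne hydroarylation of an aryl propargyl ether, in which the π-activated alkyne is attacked 6-endo-dig by the only free ortho carbon (para to the benzyloxy donor) and protodeauration releases the 2H-chromene.

Step 4
Reactants: 5 1,2,3,4-tetramethoxybenzene
Product: 8 (2,3,4,5-tetramethoxyphenyl)boronic acid, via 2,3,4,5-tetramethoxyphenyllithium 6 (not isolated), via lithium aryltriisopropoxyborate 7 (not isolated)
Conditions: n-BuLi, TMEDA, THF, 0 °C; B(OiPr)3, −78 °C to rt; 1 M HCl
Reagents that add atoms: triisopropyl borate, CC(C)OB(OC(C)C)OC(C)C; water, O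
Why: Directed ortho-metalation next to a terminal methoxy group (the two ring C–H positions are equivalent by symmetry) followed by trapping of the aryllithium with the borate and hydrolysis (lithiation–borylation) should give the boronic acid as a single regioisomer.

Step 5
Reactants: 4 7-(benzyloxy)-8-methoxy-2H-chromene; 8 (2,3,4,5-tetramethoxyphenyl)boronic acid
Product: 9 (3S)-7-(benzyloxy)-8-methoxy-3-(2,3,4,5-tetramethoxyphenyl)chroman
Conditions: 8 (3 equiv), [Rh(OH)(Fc-tfb)]2 (chiral tetrafluorobenzobarrelene diene, 5 mol % Rh, antipode as in the remark), 1,4-dioxane/H2O 10:1, 80 °C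
Reagents that add atoms: none
Why: Transmetalation of 8 to the hydroxorhodium(I)–diene complex gives an arylrhodium species that inserts the C3=C4 alkene of 4 in a syn fashion, with the aryl group on C3 and rhodium on C4, where ring A stabilises it as a π-benzyl complex; protonolysis by water (directly or after a 1,4-rhodium shift to C6' of the new aryl ring) turns C4 into CH2 and regenerates Rh–OH. The closest known reaction type is the rhodium/chiral-diene-catalysed asymmetric addition of arylboronic acids to 2H-chromenes and related non-activated cyclic alkenes (Hayashi–Miyaura-type hydroarylation). No ring is closed in this step. The C3 stereocentre is set by the C2-symmetric chiral diene, which differentiates the enantiotopic faces of the planar alkene during insertion; delivery of the aryl group to the Re face of C3 gives 3S, and this centre, a non-acidic C–H, should not erode afterwards. The step needs regioselectivity (aryl to C3, not C4), secured by the benzylic stabilisation of rhodium at C4 and by the lack of a syn β-hydrogen for β-hydride elimination, and chemoselectivity against protodeboronation of the electron-rich ortho-substituted boronic acid, met by using 8 in excess.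

Step 6
Reactants: 9 (3S)-7-(benzyloxy)-8-methoxy-3-(2,3,4,5-tetramethoxyphenyl)chroman
Product: 10 (3S)-8-methoxy-3-(2,3,4,5-tetramethoxyphenyl)chroman-7-ol
Conditions: H2 (1 atm), 10 % Pd/C, EtOAc/MeOH, rt
Reagents that add atoms: none
Why: Heterogeneous hydrogenolysis of the benzyl aryl ether should free the C7 phenol while the methyl ethers, the non-benzylic C2–O1 bond and the C3 stereocentre stay untouched.

**Compound list**

1 | 2-methoxybenzene-1,3-diol (2-methoxyresorcinol) | COc1c(O)cccc1O | starting material
2 | 3-(benzyloxy)-2-methoxyphenol | COc1c(O)cccc1OCc1ccccc1 | intermediate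
3 | 1-(benzyloxy)-2-methoxy-3-(prop-2-yn-1-yloxy)benzene | COc1c(OCC#C)cccc1OCc1ccccc1 | intermediate
4 | 7-(benzyloxy)-8-methoxy-2H-chromene | COc1c(OCc2ccccc2)ccc2C=CCOc12 | intermediate
5 | 1,2,3,4-tetramethoxybenzene | COc1ccc(OC)c(OC)c1OC | starting material
6 | (2,3,4,5-tetramethoxyphenyl)lithium (not isolated) | [Li]c1cc(OC)c(OC)c(OC)c1OC | intermediate
7 | lithium triisopropoxy(2,3,4,5-tetramethoxyphenyl)borate (not isolated) | [Li+].COc1cc([B-](OC(C)C)(OC(C)C)OC(C)C)c(OC)c(OC)c1OC | intermediate
8 | (2,3,4,5-tetramethoxyphenyl)boronic acid | COc1cc(B(O)O)c(OC)c(OC)c1OC | intermediate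
9 | (3S)-7-(benzyloxy)-8-methoxy-3-(2,3,4,5-tetramethoxyphenyl)chroman | COc1cc([C@H]2COc3c(ccc(OCc4ccccc4)c3OC)C2)c(OC)c(OC)c1OC | intermediate
10 | (3S)-8-methoxy-3-(2,3,4,5-tetramethoxyphenyl)chroman-7-ol | COc1cc([C@H]2COc3c(ccc(O)c3OC)C2)c(OC)c(OC)c1OC | target

**Step count and risks**

Total step count: 6. Longest linear sequence: 5 steps (steps 1, 2, 3, 5, 6, from 2-methoxyresorcinol).

Steps most likely to fail:

1. Step 5. Insertion of the hindered, electron-rich arylrhodium into the electron-rich alkene may be slower than protodeboronation, or the ligand may discriminate the two alkene faces poorly. The fallback sets out from 4 and returns at 9; it forms the same C3–C1' bond by cross-coupling and moves the stereocontrol to a hydrogenation. NBS in wet DMSO should give racemic trans-7-(benzyloxy)-3-bromo-8-methoxychroman-4-ol F1 by bromonium opening at benzylic C4. Acid-catalysed dehydration (TsOH, toluene, reflux) should give 7-(benzyloxy)-3-bromo-8-methoxy-2H-chromene F2. Suzuki–Miyaura coupling of F2 with 8 (Pd(dppf)Cl2, K2CO3, dioxane/H2O) should give the isoflav-3-ene 7-(benzyloxy)-8-methoxy-3-(2,3,4,5-tetramethoxyphenyl)-2H-chromene F3. Iridium-catalysed asymmetric hydrogenation of F3 with a chiral N,P-ligand complex (H2, CH2Cl2) should set C3 and give 9.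

2. Step 3. Competing 5-exo closure to a benzofuran, or oligomerisation of the acid-sensitive electron-rich chromene on the Lewis-acidic gold catalyst, may erode the cyclisation. The fallback sets out from 2 and returns at 4, bypassing 3. Magnesium-mediated ortho-formylation (MgCl2, Et3N, paraformaldehyde, MeCN, reflux) at the only free ortho position should give 4-(benzyloxy)-2-hydroxy-3-methoxybenzaldehyde F4. Schweizer annulation of F4 with vinyltriphenylphosphonium bromide (K2CO3, THF, reflux; oxa-Michael addition then intramolecular Wittig reaction) should build the pyran ring and give 4.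

3. Step 4. Incomplete metalation or loss of boron by protodeboronation during the acidic work-up of the very electron-rich ortho-alkoxy boronic acid. The fallback sets out from 5 and returns at 9. Electrophilic bromination (NBS, MeCN, rt) should give 1-bromo-2,3,4,5-tetramethoxybenzene F5. Miyaura borylation (B2pin2, Pd(dppf)Cl2, KOAc, dioxane, 90 °C) should give the more robust pinacol ester 2-(2,3,4,5-tetramethoxyphenyl)-4,4,5,5-tetramethyl-1,3,2-dioxaborolane F6. F6 takes the place of 8 in step 5 (with aqueous K3PO4 added) to give 9.

**Further compounds**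

F1 | step 5 | racemic trans-(3R,4R)-7-(benzyloxy)-3-bromo-8-methoxychroman-4-ol (one enantiomer drawn) | COc1c(OCc2ccccc2)ccc2c1OC[C@@H](Br)[C@@H]2O
F2 | step 5 | 7-(benzyloxy)-3-bromo-8-methoxy-2H-chromene | COc1c(OCc2ccccc2)ccc2C=C(Br)COc12
F3 | step 5 | 7-(benzyloxy)-8-methoxy-3-(2,3,4,5-tetramethoxyphenyl)-2H-chromene | COc1cc(C2=Cc3ccc(OCc4ccccc4)c(OC)c3OC2)c(OC)c(OC)c1OC
F4 | step 3 | 4-(benzyloxy)-2-hydroxy-3-methoxybenzaldehyde | COc1c(O)c(C=O)ccc1OCc1ccccc1
F5 | step 4 | 1-bromo-2,3,4,5-tetramethoxybenzene | COc1cc(Br)c(OC)c(OC)c1OC
F6 | step 4 | 2-(2,3,4,5-tetramethoxyphenyl)-4,4,5,5-tetramethyl-1,3,2-dioxaborolane | COc1cc(B2OC(C)(C)C(C)(C)O2)c(OC)c(OC)c1OC
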